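The route rests on cutting the C4–C4a bond of the pyranone (ring C). In the target the C4 carbonyl ties furan carbon C3 to A-ring carbon C4a, and C4a lies between the oxygen-bearing carbons C5 and C8a. The key step uses exactly this: LDA, held by a C3 diethylamide, removes the A-ring hydrogen flanked by two oxygens, and the aryllithium acylates itself on the amide, closing ring C and finishing the skeleton without acid. The precursor 22 is a benzofuran carrying the bis-MOM phloroglucinol ether at C2, CONEt2 at C3 and the finished (S)-dihydrofuran with a TES-protected carbinol, whose stereocentre comes from Shi epoxidation and invertive ring closure.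

Key step: step 15

Remark: locants C2–C8a are those of the chromen-4-one core (C2 and C3 are shared with the furan; A ring = C4a–C8a). The D-fructose-derived Shi ketone is assumed to attack the prenyl alkene with its usual facial sense, which corresponds to the (R)-epoxide.

Step 1
Reactants: 1 resorcinol
Product: 2 1,3-bis(methoxymethoxy)benzene
Conditions: MOMCl (2.4 equiv), NaH (2.4 equiv), DMF, 0 °C → rt
Reagents that add atoms: chloromethyl methyl ether (MOMCl), COCCl
Why: Williamson-type O-alkylation of the bis-phenoxide installs two acetal ethers that will jointly direct lithiation to the carbon between them.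

Step 2
Reactants: 2 1,3-bis(methoxymethoxy)benzene; 3 prenyl bromide
Product: 5 1,3-bis(methoxymethoxy)-2-(3-methylbut-2-enyl)benzene, via aryllithium 4 (not isolated)
Conditions: n-BuLi (1.1 equiv), THF, 0 °C → rt; CuI (10 mol %), 3 (1.2 equiv), −40 °C → rt
Reagents that add atoms: none
Why: Directed ortho metalation takes place at C2 under the cooperative effect of both MOM ethers, and copper-assisted SN2 allylation of the aryllithium with the primary allylic bromide gives the linear prenyl arene.

Step 3
Reactants: 5 1,3-bis(methoxymethoxy)-2-(3-methylbut-2-enyl)benzene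
Product: 6 2-(3-methylbut-2-enyl)benzene-1,3-diol (2-prenylresorcinol)
Conditions: conc. HCl (cat.), MeOH, 40 °C
Reagents that add atoms: none
Why: Acid-catalysed transacetalisation to methanol frees both phenols, and catalytic acid at mild temperature stays short of the conditions under which an o-prenylphenol closes to a chroman.

Step 4
Reactants: 6 2-prenylresorcinol
Product: 7 1,3-bis(tert-butyldimethylsilyloxy)-2-(3-methylbut-2-enyl)benzene
Conditions: TBSCl (2.5 equiv), imidazole (5 equiv), DMF, rt
Reagents that add atoms: tert-butyldimethylsilyl chloride (TBSCl), CC(C)(C)[Si](C)(C)Cl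
Why: Standard silylation gives fluoride-labile phenol protection that withstands the buffered oxidant of the next step, which a free resorcinol would not.

Step 5
Reactants: 7 1,3-bis(tert-butyldimethylsilyloxy)-2-(3-methylbut-2-enyl)benzene
Product: 8 (R)-3-[2,6-bis(tert-butyldimethylsilyloxy)benzyl]-2,2-dimethyloxirane
Conditions: D-fructose-derived Shi ketone (30 mol %), Oxone, K2CO3, Bu4NHSO4 (cat.), MeCN–DMM / aq. Na2B4O7–Na2EDTA buffer, 0 °C
Reagents that add atoms: Oxone (active component potassium peroxymonosulfate), [K+].[O-]S(=O)(=O)OO
Why: Shi asymmetric epoxidation, in which the chiral dioxirane transfers oxygen to the trisubstituted alkene through a spiro transition state, so that catalyst control sets the (R) configuration at the secondary epoxide carbon, the source of the only stereocentre of the target.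

Step 6
Reactants: 8 (R)-3-[2,6-bis(tert-butyldimethylsilyloxy)benzyl]-2,2-dimethyloxirane
Product: 10 (S)-2-(2-hydroxypropan-2-yl)-2,3-dihydrobenzofuran-4-ol, via epoxy-resorcinol phenoxide 9 (not isolated)
Conditions: TBAF (2.5 equiv), THF, 0 °C → rt; aq. NH4Cl
Reagents that add atoms: none
Why: Fluoride desilylation releases phenoxide 9, which opens the epoxide at its secondary carbon by 5-exo-tet SN2 attack with inversion, (R) to (S), and because the two phenols are interchanged by rotation of the ring only one constitution can result.

Step 7
Reactants: 10 (S)-2-(2-hydroxypropan-2-yl)-2,3-dihydrobenzofuran-4-ol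
Product: 11 (S)-5-bromo-2-(2-hydroxypropan-2-yl)-2,3-dihydrobenzofuran-4-ol
Conditions: NBS (1.0 equiv), i-Pr2NH (10 mol %), CH2Cl2, −20 → 0 °C
Reagents that add atoms: N-bromosuccinimide (NBS), O=C1CCC(=O)N1Br
Why: Amine-mediated ortho-bromination of a phenol, in which the N-bromoamine formed from NBS hydrogen-bonds to the phenol and delivers bromine to the only free ortho carbon (C5) in preference to the para carbon (C7).

Step 8
Reactants: 12 propiolic acid; 13 diethylamine
Product: 14 N,N-diethylprop-2-ynamide
Conditions: DCC (1.05 equiv), CH2Cl2, −20 → 0 °C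
Reagents that add atoms: none
Why: Carbodiimide amide coupling at low temperature outruns conjugate addition of the amine to the alkyne.

Step 9
Reactants: 11 (S)-5-bromo-2-(2-hydroxypropan-2-yl)-2,3-dihydrobenzofuran-4-ol; 14 N,N-diethylprop-2-ynamide
Product: 15 (S,E)-3-{[5-bromo-2-(2-hydroxypropan-2-yl)-2,3-dihydrobenzofuran-4-yl]oxy}-N,N-diethylacrylamide
Conditions: DABCO (20 mol %), MeCN, rt → 40 °C
Reagents that add atoms: none
Why: Amine-catalysed oxa-Michael addition of the phenol to the electron-poor alkyne gives the (E)-β-aryloxyacrylamide, while the tertiary alcohol is too hindered and too weakly acidic to compete.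

Step 10
Reactants: 15 (S,E)-β-(bromoaryloxy)acrylamide
Product: 16 N,N-diethylbenzofuran-3-carboxamide bearing the (S)-2-(2-hydroxypropan-2-yl)dihydrofuran fused at C6 (oxygen) and C7 (CH2)
Conditions: Pd(OAc)2 (5 mol %), PPh3 (15 mol %), K2CO3 (2 equiv), DMF, 100 °C
Reagents that add atoms: none
Why: Intramolecular Heck-type cyclisation of a β-(2-bromoaryloxy)acrylic acid derivative joins the brominated arene carbon to the α-carbon of the acrylamide and, after loss of HBr, gives the aromatic furan, which is the established entry to benzofuran-3-carboxylic acid derivatives.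

Step 11
Reactants: 16 tricyclic hydroxy amide
Product: 17 triethylsilyl ether of 16
Conditions: TESOTf (1.5 equiv), 2,6-lutidine (2.5 equiv), CH2Cl2, 0 °C
Reagents that add atoms: triethylsilyl triflate (TESOTf), CC[Si](CC)(CC)OS(=O)(=O)C(F)(F)F
Why: A silyl triflate with a hindered pyridine base silylates even a tertiary alcohol, which removes the only acidic O–H before the two lithiation steps.

Step 12
Reactants: 17 TES-protected tricyclic amide
Product: 19 2-bromo derivative of 17 (bromine on furan C2), via 2-lithiobenzofuran 18 (not isolated)
Conditions: LDA (1.2 equiv), THF, −78 °C; BrCl2C–CCl2Br (1.3 equiv), −78 → −20 °C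
Reagents that add atoms: 1,2-dibromo-1,1,2,2-tetrachloroethane, ClC(Cl)(Br)C(Cl)(Cl)Br
Why: The furan C2–H is the most acidic C–H and lies next to the directing amide, so directed lithiation is regiospecific and the stable 2-lithiobenzofuran is brominated by halogen transfer from the polyhaloethane.

Step 13
Reactants: 20 phloroglucinol
Product: 21 3,5-bis(methoxymethoxy)phenol
Conditions: MOMCl (2.0 equiv), i-Pr2NEt (2.2 equiv), CH2Cl2–DMF, 0 °C → rt
Reagents that add atoms: chloromethyl methyl ether (MOMCl), COCCl
Why: Statistical twofold O-alkylation of the symmetric triol gives the bis-MOM phenol, which is separable by chromatography from the mono- and tris-ethers.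

Step 14
Reactants: 19 2-bromobenzofuran-3-carboxamide; 21 3,5-bis(methoxymethoxy)phenol
Product: 22 N,N-diethyl 2-[3,5-bis(methoxymethoxy)phenoxy]benzofuran-3-carboxamide fused to the (S)-dihydrofuran that carries the TES-protected carbinol
Conditions: CuI (10 mol %), N,N-dimethylglycine (30 mol %), Cs2CO3 (2 equiv), dioxane, 90 °C
Reagents that add atoms: none
Why: Ullmann-type copper-catalysed C–O coupling of a heteroaryl bromide with a phenol, helped by the neighbouring amide, which can chelate copper and also activates C2 towards addition–elimination.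

Step 15
Reactants: 22 2-aryloxybenzofuran-3-carboxamide
Product: 25 TES/bis-MOM-protected target, via A-ring aryllithium 23 (not isolated), via lithium hemiaminal 24 (not isolated)
Conditions: LDA (3.5 equiv), THF, −78 → 0 °C; cold aq. NH4Cl
Reagents that add atoms: none
Why: The diethylamide carbonyl binds LDA and carries it over the C2–O bridge to the A ring, where the C–H between the aryloxy and MOM oxygens is removed in an uphill, reversible equilibrium to give aryllithium 23. 23 adds to the amide carbonyl in a 6-exo-trig closure that forms C4–C4a, and adduct 24 should keep its diethylamino group until the cold buffered quench, so that no free amide base meets the electrophilic O–C–O carbon of the product. The closest known reaction type is directed remote metalation with cyclisation (an anionic Friedel–Crafts equivalent), by which 2-aryloxybenzamides are converted into xanthones. No stereocentre is created, and the (S) centre carries no acidic hydrogen and is not touched. The step needs site selectivity: the two productive A-ring positions are related by symmetry, whereas anions at the carbon between the two MOM ethers or on the B ring have no carbonyl within reach and return to the C–H form through diisopropylamine, so only the cyclising anion is drained. Holding the temperature at or below 0 °C guards the dihydrofuran against base-induced opening through its benzylic CH2.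

Step 16
Reactants: 25 TES/bis-MOM-protected target
Product: 26 target CNP0193284.1, the (S)-configured 5,7-dihydroxy coumaronochromone with the 2-(2-hydroxypropan-2-yl)dihydrofuran
Conditions: HCl (2 M in MeOH)–THF, 40 °C
Reagents that add atoms: none
Why: Acid-catalysed methanolysis cleaves the two aryl MOM acetals and the TES ether in one operation, while the aromatic core and the tertiary carbinol, which the adjacent C–O bond deactivates towards ionisation, are expected to persist.

Compound list
1 | resorcinol | Oc1cccc(O)c1 | starting material
2 | 1,3-bis(methoxymethoxy)benzene | COCOc1cccc(OCOC)c1 | intermediate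
3 | prenyl bromide | CC(C)=CCBr | starting material
4 | 2-lithio-1,3-bis(methoxymethoxy)benzene | [Li]c1c(OCOC)cccc1OCOC | intermediate
5 | 1,3-bis(methoxymethoxy)-2-(3-methylbut-2-enyl)benzene | COCOc1cccc(OCOC)c1CC=C(C)C | intermediate
6 | 2-(3-methylbut-2-enyl)benzene-1,3-diol | CC(C)=CCc1c(O)cccc1O | intermediate
7 | 1,3-bis(tert-butyldimethylsilyloxy)-2-(3-methylbut-2-enyl)benzene | CC(C)=CCc1c(O[Si](C)(C)C(C)(C)C)cccc1O[Si](C)(C)C(C)(C)C | intermediate
8 | (R)-3-[2,6-bis(tert-butyldimethylsilyloxy)benzyl]-2,2-dimethyloxirane | CC1(C)O[C@@H]1Cc1c(O[Si](C)(C)C(C)(C)C)cccc1O[Si](C)(C)C(C)(C)C | intermediate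
9 | (R)-2-[(3,3-dimethyloxiran-2-yl)methyl]benzene-1,3-diol, present as its phenoxide | CC1(C)O[C@@H]1Cc1c(O)cccc1O | intermediate
10 | (S)-2-(2-hydroxypropan-2-yl)-2,3-dihydrobenzofuran-4-ol | CC(C)(O)[C@@H]1Cc2c(O)cccc2O1 | intermediate
11 | (S)-5-bromo-2-(2-hydroxypropan-2-yl)-2,3-dihydrobenzofuran-4-ol | CC(C)(O)[C@@H]1Cc2c(O)c(Br)ccc2O1 | intermediate
12 | propiolic acid | C#CC(=O)O | starting material
13 | diethylamine | CCNCC | starting material
14 | N,N-diethylprop-2-ynamide | C#CC(=O)N(CC)CC | intermediate
15 | (S,E)-3-{[5-bromo-2-(2-hydroxypropan-2-yl)-2,3-dihydrobenzofuran-4-yl]oxy}-N,N-diethylacrylamide | CC(C)(O)[C@@H]1Cc2c(O/C=C/C(=O)N(CC)CC)c(Br)ccc2O1 | intermediate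
16 | N,N-diethylbenzofuran-3-carboxamide fused at C6 (O) and C7 (CH2) to the (S)-2-(2-hydroxypropan-2-yl)dihydrofuran | CC(C)(O)[C@@H]1Cc2c(ccc3c2occ3C(=O)N(CC)CC)O1 | intermediate
17 | triethylsilyl ether of 16 | CC(C)(O[Si](CC)(CC)CC)[C@@H]1Cc2c(ccc3c2occ3C(=O)N(CC)CC)O1 | intermediate
18 | 2-lithio derivative of 17 | CC(C)(O[Si](CC)(CC)CC)[C@@H]1Cc2c(ccc3c2oc([Li])c3C(=O)N(CC)CC)O1 | intermediate
19 | 2-bromo derivative of 17 | CC(C)(O[Si](CC)(CC)CC)[C@@H]1Cc2c(ccc3c2oc(Br)c3C(=O)N(CC)CC)O1 | intermediate
20 | phloroglucinol | Oc1cc(O)cc(O)c1 | starting material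
21 | 3,5-bis(methoxymethoxy)phenol | COCOc1cc(O)cc(OCOC)c1 | intermediate
22 | key-step precursor, 2-[3,5-bis(methoxymethoxy)phenoxy] derivative of 17 | CC(C)(O[Si](CC)(CC)CC)[C@@H]1Cc2c(ccc3c2oc(Oc2cc(OCOC)cc(OCOC)c2)c3C(=O)N(CC)CC)O1 | intermediate
23 | A-ring aryllithium, lithium between the aryloxy and MOM oxygens | CC(C)(O[Si](CC)(CC)CC)[C@@H]1Cc2c(ccc3c2oc(Oc2cc(OCOC)cc(OCOC)c2[Li])c3C(=O)N(CC)CC)O1 | intermediate
24 | lithium hemiaminal at C4 (transient C4 configuration undefined) | CC(C)(O[Si](CC)(CC)CC)[C@@H]1Cc2c(ccc3c2oc2Oc4cc(OCOC)cc(OCOC)c4C(O[Li])(N(CC)CC)c23)O1 | intermediate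
25 | TES/bis-MOM-protected target | CC(C)(O[Si](CC)(CC)CC)[C@@H]1Cc2c(ccc3c2oc2oc4cc(OCOC)cc(OCOC)c4c(=O)c23)O1 | intermediate
26 | CNP0193284.1 | CC(C)(O)[C@@H]1Cc2c(ccc3c2oc2oc4cc(O)cc(O)c4c(=O)c23)O1 | target

Total step count: 16. Longest linear sequence: 14 steps from resorcinol (steps 1–7, 9–12, 14–16).

Steps most likely to fail

1. Step 15 (key step). Metalation may stall at unproductive sites. The amide base may attack furan C2 with loss of the aryloxide, or the dihydrofuran may open by base-induced elimination. Fallback: the carbanion site is fixed by a halogen instead of by an acidity difference. Setting out from 22, NBS (1 equiv, MeCN, −20 °C) should brominate the most electron-rich ring para to a MOM ether, that is at the carbon between the aryloxy and MOM oxygens, to give the 2'-bromo precursor F1. n-BuLi (THF, −78 °C) then produces the same aryllithium 23 by bromine–lithium exchange, quickly and without any amide base. Parham-type cycliacylation through 24 comes back to the route at 25.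

2. Step 7. Bromine may enter para to the phenol or enter twice, because both open positions are activated by two oxygens. Fallback: no halogen is used. Setting out from 10, oxa-Michael addition to 14 under the conditions of step 9 gives the bromine-free (E)-aryloxyacrylamide F2. A palladium(II)-catalysed dehydrogenative cyclisation then closes the furan (Pd(OAc)2, Cu(OAc)2 as oxidant, DMF, 100–110 °C; Fujiwara–Moritani type, known for 3-aryloxyacrylates). The tether can reach only the one free ortho carbon, and the route is rejoined at 16.

3. Step 14. Coupling at the hindered C2 beside the twisted amide may be slow, so that hydrolysis or loss of bromine from C2 takes over. Fallback: uncatalysed ipso-substitution of a sulfone. Setting out from 17, lithiation as in step 12 (18) and quenching with dimethyl disulfide gives the 2-methylthio compound F3. mCPBA (2.2 equiv, CH2Cl2, 0 °C) gives the 2-methylsulfonyl compound F4. The caesium phenoxide of 21 (Cs2CO3, DMF, rt → 50 °C) then displaces methanesulfinate by addition–elimination at C2, which comes back to the route at 22.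

Further compounds
F1 | step 15 | 2'-bromo derivative of 22 (bromine between the aryloxy and MOM oxygens of the A ring) | CC(C)(O[Si](CC)(CC)CC)[C@@H]1Cc2c(ccc3c2oc(Oc2cc(OCOC)cc(OCOC)c2Br)c3C(=O)N(CC)CC)O1
F2 | step 7 | (S,E)-N,N-diethyl-3-{[2-(2-hydroxypropan-2-yl)-2,3-dihydrobenzofuran-4-yl]oxy}acrylamide | CC(C)(O)[C@@H]1Cc2c(O/C=C/C(=O)N(CC)CC)cccc2O1
F3 | step 14 | 2-methylthio derivative of 17 | CC(C)(O[Si](CC)(CC)CC)[C@@H]1Cc2c(ccc3c2oc(SC)c3C(=O)N(CC)CC)O1
F4 | step 14 | 2-methylsulfonyl derivative of 17 | CC(C)(O[Si](CC)(CC)CC)[C@@H]1Cc2c(ccc3c2oc(S(C)(=O)=O)c3C(=O)N(CC)CC)O1
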